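The leftover comes first: in these runs, whatever product and intermediate do not hold of the charge is substrate still waiting.

| flask | substrate | partner | remark | time |
|---|---|---|---|---|
| larch | 28 mM | 28 mM | the very flask that is asked about, followed so far |  |
| alder | 14 mM | 28 mM | run made earlier |  |
| flask | 28 mM | 28.0 mM |  | 5.0 min |

larch run (percent of the substrate charged)

| time / s | intermediate / % | product / % |
|---|---|---|
| 25.0 | 10.5 | 29.5 |
| 30.0 | 9.9 | 34.7 |
| 40.0 | 11.1 | 43.5 |
| 50.0 | 11.6 | 52.0 |
| 60.0 | 12.1 | 57.5 |

alder run (percent of the substrate charged)

| time / min | intermediate / % | product / % |
|---|---|---|
| 0.417 | 7.0 | 32.0 |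
| 0.667 | 8.1 | 47.1 |
| 1.00 | 6.8 | 62.8 |
| 1.50 | 5.5 | 78.6 |
| 2.50 | 2.3 | 93.0 |
| 4.00 | 0 | 99.3 |

(standard deviation of a reading: 0.5 percentage points)

1. the best time, 5.0 min at the latest, for intermediate
2. the amount of intermediate, in percent of the substrate charged, at that time



How fast does that leftover go? In the alder run the making constant, the fraction of the substrate present that is lost per minute, comes to 1.23 /min. The larch run reads 1.17 /min, on twice the substrate.

Where does the loss go? I let none bypass the intermediate, which is my guess and differs from the forecast's split.

And the intermediate? In the larch readings it stays between 9.9% and 12.1%, so freeze it (the steady-state approximation): making nearly equals clearing, and the clearing constant is then the making constant times substrate over intermediate.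

Does that separate the runs? Yes. The readings of larch at 60.0 s and alder at 1.00 min both leave 30.4% of the substrate charged, yet the frozen balance reads larch clearing at 3.09 /min, slower than alder's 5.50 /min.

So must the peak wait for the substrate to go? No: it comes where making falls to clearing. I expect it after 60.0 s, with substrate still present, but partner was never read, so I name no time.

The forecast says 2.5 min and 14%: the intermediate should “keep creeping up past 60 s, flatten near 14% once substrate is gone”.

The larch flask peaks at 1.74 min with 13.6%.

    partner → decomposed reagent (k = 4.50 × 10⁻⁴ /s)
    partner ⇌ dormant form (K = 0.920, k = 0.0130 /s)
    partner + intermediate → product (k = 8.60 /M/s)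
    substrate → intermediate (k = 0.0200 /s)

At that peak larch still holds 12.5% substrate, and the frozen balance gives a clearing constant of 1.13 /min, below the 3.09 /min read at 60.0 s. In the same flask with 110 mM substrate, the making constant leaves 0.213% of the substrate at 5.0 min; one partner per product allows 25.5% product, so I reckon about 74.3% intermediate. The computed flask holds 0.248% substrate, 25.2% product and 74.5% intermediate.

The numbers in the tables were computed from invented constants, noise included.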